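**Retrosynthetic overview**
1. The C12–C13 bond is cut last. The 13R alcohol 36 (target with O15/O17 as triethylsilyl ethers and the acid as its 2-(trimethylsilyl)ethyl ester) comes, after a planned C13 oxidation/reduction adjustment, from a nickel-catalysed reductive coupling of enyne 17 (C1–C12) with aldehyde 33 (C13–C23).
2. Enabling feature: C13 is a carbinol on C12 of the (9E,11E)-diene with H-11 cis to C13. This is the syn H/C adduct of a C11≡C12 methyl alkyne, and its conjugation to C9=C10 fixes the regiochemistry; no ring takes part.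
3. Enyne 17: C5 by organocatalytic malonate Michael addition, C7/C8 by (Z)-crotylboration, then lactonisation/dealkoxycarbonylation, ozonolysis, Takai iodo-olefination, Sonogashira coupling and Horner–Wadsworth–Emmons olefination.
4. Aldehyde 33: three Wittig reactions on 2-methyloxazole-4-carbaldehyde, Evans syn aldol (C16, C17), Claisen-type two-carbon extension, 1,3-anti reduction (C15), silylation, partial ester reduction.
5. Rings: the oxazole is purchased; the δ-lactone is the only ring formed (step 4).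

Key step: step 20

Remark: atoms are numbered along the chain from the carboxyl carbon C1 to C23 (the CH bearing the oxazole). In this numbering the target is 5R,7R,8R,13R,15S,16S,17R, with a cis-4,6-disubstituted δ-lactone (C5/C7), a 13,15-syn and a 15,17-anti diol, and all olefins E.
Assumption: the (Z)-crotylborane of step 3 and Dess–Martin periodinane are used as standard prepared reagents; all numbered starting materials are catalogue compounds.

**Western fragment (C1–C12)**

Step 1
Reactants: 1 4,4-diethoxybut-1-ene; 2 (E)-crotonaldehyde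
Product: 3 (2E)-5,5-diethoxypent-2-enal
Conditions: second-generation Hoveyda–Grubbs catalyst (3 mol %), 2 (4 equiv), CH2Cl2, 40 °C
Reagents that add atoms: none
Why: Olefin cross-metathesis of a terminal homoallylic olefin with excess crotonaldehyde should give the (E)-enal with loss of propene.

Step 2
Reactants: 3 (2E)-5,5-diethoxypent-2-enal; 4 dimethyl malonate
Product: 5 dimethyl 2-[(3S)-1,1-diethoxy-5-oxopentan-3-yl]propanedioate
Conditions: (S)-2-{bis[3,5-bis(trifluoromethyl)phenyl](trimethylsilyloxy)methyl}pyrrolidine (10 mol %), EtOH, 0 °C to rt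
Reagents that add atoms: none
Why: In this organocatalytic iminium Michael addition the (S)-diarylprolinol silyl ether forms an (E)-iminium ion with one face shielded, so malonate should add to the β-carbon from the open face and set the 3S centre, which becomes C5 (R) of the target.

Step 3
Reactants: 5 dimethyl 2-[(3S)-1,1-diethoxy-5-oxopentan-3-yl]propanedioate
Product: 6 dimethyl 2-[(3S,5R,6R)-1,1-diethoxy-5-hydroxy-6-methyloct-7-en-3-yl]propanedioate
Conditions: (Z)-crotyl-B(Ipc)2 [Ipc = isopinocampheyl from (+)-α-pinene], THF, −78 °C; then NaBO3·4H2O, THF/H2O, rt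
Reagents that add atoms: (Z)-crotyldiisopinocampheylborane, C/C=C\CB([C@@H]1C[C@@H]2C[C@H]([C@H]1C)C2(C)C)[C@@H]1C[C@@H]2C[C@H]([C@H]1C)C2(C)C
Why: Brown (Z)-crotylboration through a chair six-membered transition state should give the 7,8-syn homoallylic alcohol, and the isopinocampheyl groups select the aldehyde face that makes C7 and C8 both R irrespective of the remote C5 centre.

Step 4
Reactants: 6 dimethyl 2-[(3S,5R,6R)-1,1-diethoxy-5-hydroxy-6-methyloct-7-en-3-yl]propanedioate
Product: 8 (4S,6R)-6-[(2R)-but-3-en-2-yl]-4-(2,2-diethoxyethyl)oxan-2-one, via carbomethoxy lactone 7 (not isolated)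
Conditions: NaCl, H2O, DMSO, 130 °C
Reagents that add atoms: none
Why: Lactonisation of the δ-hydroxy malonate followed by Krapcho dealkoxycarbonylation should give the δ-lactone, in which the pre-set C5 and C7 centres place both substituents equatorial (cis).

Step 5
Reactants: 8 (4S,6R)-6-[(2R)-but-3-en-2-yl]-4-(2,2-diethoxyethyl)oxan-2-one
Product: 9 (2S)-2-[(2R,4S)-4-(2,2-diethoxyethyl)-6-oxooxan-2-yl]propanal
Conditions: O3, CH2Cl2, −78 °C (Sudan red end point); then PPh3, −78 °C to rt
Reagents that add atoms: ozone, [O-][O+]=O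
Why: Ozonolysis with reductive work-up cleaves the only C=C bond to the α-methyl aldehyde without base, so the C8 centre should not epimerise.

Step 6
Reactants: 9 (2S)-2-[(2R,4S)-4-(2,2-diethoxyethyl)-6-oxooxan-2-yl]propanal
Product: 10 (4S,6R)-4-(2,2-diethoxyethyl)-6-[(2R,3E)-4-iodobut-3-en-2-yl]oxan-2-one
Conditions: CrCl2, CHI3, THF, 0 °C to rt
Reagents that add atoms: iodoform, IC(I)I
Why: Takai olefination with the geminal dichromium species from CHI3 and divalent chromium should give the (E)-vinyl iodide under non-basic conditions that keep C8 intact.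

Step 7
Reactants: 10 (4S,6R)-4-(2,2-diethoxyethyl)-6-[(2R,3E)-4-iodobut-3-en-2-yl]oxan-2-one; 11 propyne
Product: 12 (4S,6R)-4-(2,2-diethoxyethyl)-6-[(2R,3E)-hept-3-en-5-yn-2-yl]oxan-2-one
Conditions: Pd(PPh3)2Cl2 (5 mol %), CuI (10 mol %), Et3N, THF, rt
Reagents that add atoms: none
Why: Sonogashira coupling of the (E)-vinyl iodide with propyne proceeds with retention of olefin geometry and should give the (E)-1,3-enyne.

Step 8
Reactants: 12 (4S,6R)-4-(2,2-diethoxyethyl)-6-[(2R,3E)-hept-3-en-5-yn-2-yl]oxan-2-one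
Product: 13 2-{(2R,4S)-2-[(2R,3E)-hept-3-en-5-yn-2-yl]-6-oxooxan-4-yl}acetaldehyde
Conditions: pyridinium p-toluenesulfonate, acetone/H2O (4:1), 50 °C
Reagents that add atoms: water, O
Why: Mild acid-catalysed acetal hydrolysis should release the aldehyde while the δ-lactone and the enyne survive.

Step 9
Reactants: 14 diethylphosphonoacetic acid; 15 2-(trimethylsilyl)ethanol
Product: 16 2-(trimethylsilyl)ethyl 2-(diethoxyphosphoryl)acetate
Conditions: DCC, DMAP (cat.), CH2Cl2, 0 °C to rt
Reagents that add atoms: none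
Why: Steglich esterification with carbodiimide activation and DMAP catalysis should give the fluoride-labile phosphonoacetate.

Step 10
Reactants: 13 2-{(2R,4S)-2-[(2R,3E)-hept-3-en-5-yn-2-yl]-6-oxooxan-4-yl}acetaldehyde; 16 2-(trimethylsilyl)ethyl 2-(diethoxyphosphoryl)acetate
Product: 17 2-(trimethylsilyl)ethyl (2E)-4-{(2R,4R)-2-[(2R,3E)-hept-3-en-5-yn-2-yl]-6-oxooxan-4-yl}but-2-enoate
Conditions: LiCl, DBU, MeCN, 0 °C to rt
Reagents that add atoms: none
Why: Horner–Wadsworth–Emmons olefination under Masamune–Roush conditions should give the (E)-enoate without touching the lactone or the enyne.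

**Eastern fragment (C13–C23)**

Step 11
Reactants: 18 2-methyl-1,3-oxazole-4-carbaldehyde; 19 2-(triphenylphosphoranylidene)propanal
Product: 20 (2E)-2-methyl-3-(2-methyl-1,3-oxazol-4-yl)prop-2-enal
Conditions: toluene, 90 °C
Reagents that add atoms: none
Why: Wittig olefination with a stabilised α-methyl ylide should give the (E)-trisubstituted enal.

Step 12
Reactants: 20 (2E)-2-methyl-3-(2-methyl-1,3-oxazol-4-yl)prop-2-enal; 21 (triphenylphosphoranylidene)acetaldehyde
Product: 22 (2E,4E)-4-methyl-5-(2-methyl-1,3-oxazol-4-yl)penta-2,4-dienal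
Conditions: toluene, 80 °C
Reagents that add atoms: none
Why: Wittig olefination with the stabilised formylmethylene ylide should extend the enal by two carbons to the (E,E)-dienal.

Step 13
Reactants: 22 (2E,4E)-4-methyl-5-(2-methyl-1,3-oxazol-4-yl)penta-2,4-dienal; 19 2-(triphenylphosphoranylidene)propanal
Product: 23 (2E,4E,6E)-2,6-dimethyl-7-(2-methyl-1,3-oxazol-4-yl)hepta-2,4,6-trienal
Conditions: toluene, 100 °C
Reagents that add atoms: none
Why: A second Wittig olefination with the stabilised α-methyl ylide should complete the (E,E,E)-trienal.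

Step 14
Reactants: 23 (2E,4E,6E)-2,6-dimethyl-7-(2-methyl-1,3-oxazol-4-yl)hepta-2,4,6-trienal; 24 (4R)-4-benzyl-3-propanoyl-1,3-oxazolidin-2-one
Product: 26 (4R)-4-benzyl-3-[(2R,3R,4E,6E,8E)-3-hydroxy-2,4,8-trimethyl-9-(2-methyl-1,3-oxazol-4-yl)nona-4,6,8-trienoyl]-1,3-oxazolidin-2-one, via dibutylboron Z-enolate 25 (not isolated)
Conditions: Bu2BOTf, i-Pr2NEt, CH2Cl2, −78 to 0 °C; then 23, −78 to 0 °C; pH 7 buffer, MeOH, 30% H2O2, 0 °C
Reagents that add atoms: none
Why: In this Evans syn aldol reaction the (Z)-boron enolate reacts through a Zimmerman–Traxler transition state in which the (R)-benzyl auxiliary selects one enolate face and sets C16 and C17 (2R,3R in the adduct).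

Step 15
Reactants: 26 Evans aldol adduct
Product: 27 (2R,3R,4E,6E,8E)-3-hydroxy-N-methoxy-N,2,4,8-tetramethyl-9-(2-methyl-1,3-oxazol-4-yl)nona-4,6,8-trienamide
Conditions: MeNHOMe·HCl, AlMe3, THF/CH2Cl2, −20 to 0 °C
Reagents that add atoms: N,O-dimethylhydroxylamine hydrochloride, CNOC.Cl
Why: Aluminium amide transamidation of the β-hydroxy imide should give the Weinreb amide and return the auxiliary.

Step 16
Reactants: 27 Weinreb amide; 28 methyl acetate
Product: 30 methyl (4R,5R,6E,8E,10E)-5-hydroxy-4,6,10-trimethyl-11-(2-methyl-1,3-oxazol-4-yl)-3-oxoundeca-6,8,10-trienoate, via lithium enolate of methyl acetate 29 (not isolated)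
Conditions: LiN(i-Pr)2 (3.5 equiv), THF, −78 °C; then 27, −78 to −40 °C
Reagents that add atoms: none
Why: Claisen-type acylation of the lithium ester enolate by the Weinreb amide, whose chelated tetrahedral intermediate prevents double addition, should give the δ-hydroxy β-keto ester.

Step 17
Reactants: 30 δ-hydroxy β-keto ester
Product: 31 methyl (3S,4S,5R,6E,8E,10E)-3,5-dihydroxy-4,6,10-trimethyl-11-(2-methyl-1,3-oxazol-4-yl)undeca-6,8,10-trienoate
Conditions: Me4NBH(OAc)3, MeCN/AcOH (1:1), −30 °C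
Reagents that add atoms: none
Why: In the Evans–Saksena reduction the C17 hydroxyl exchanges onto boron and delivers hydride intramolecularly through a chair transition state, which should give the 15,17-anti diol and thus the 15S centre.

Step 18
Reactants: 31 anti-diol ester
Product: 32 methyl (3S,4S,5R,6E,8E,10E)-4,6,10-trimethyl-11-(2-methyl-1,3-oxazol-4-yl)-3,5-bis(triethylsilyloxy)undeca-6,8,10-trienoate
Conditions: Et3SiOTf, 2,6-lutidine, CH2Cl2, −78 °C
Reagents that add atoms: triethylsilyl trifluoromethanesulfonate, CC[Si](CC)(CC)OS(=O)(=O)C(F)(F)F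
Why: Silylation of both secondary alcohols with a silyl triflate and a hindered pyridine should give the bis(triethylsilyl) ether.

Step 19
Reactants: 32 bis(triethylsilyl) ether ester
Product: 33 (3S,4S,5R,6E,8E,10E)-4,6,10-trimethyl-11-(2-methyl-1,3-oxazol-4-yl)-3,5-bis(triethylsilyloxy)undeca-6,8,10-trienal
Conditions: i-Bu2AlH (1.2 equiv), CH2Cl2, −78 °C; aq Rochelle salt
Reagents that add atoms: none
Why: Partial reduction of the methyl ester with i-Bu2AlH at low temperature should stop at the aldehyde because the aluminium hemiacetal is stable until work-up.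

**Fragment union and endgame**

Step 20
Reactants: 17 enyne (C1–C12); 33 aldehyde (C13–C23)
Product: 34 coupling product, the 15,17-bis(triethylsilyl) ether 2-(trimethylsilyl)ethyl ester of the target as a mixture of C13 epimers
Conditions: Ni(cod)2 (15 mol %), tricyclopentylphosphine (30 mol %), Et3B (2.5 equiv), EtOAc, rt
Reagents that add atoms: none
Why: Zerovalent nickel binds enyne 17 and aldehyde 33 and undergoes oxidative cyclisation to an oxanickelacyclopentene with the new C–C bond at the alkyne carbon remote from the conjugated C9=C10 olefin (C12); ethyl transfer from Et3B, β-hydride elimination and C–H reductive elimination then deliver H to C11 cis to C13, so the C12–C13 bond, the (11E)-trisubstituted olefin and the complete (9E,11E)-diene arise in one operation from an alkyne that needs no stereodefined vinyl metal or halide. The closest known reaction type is the nickel-catalysed, trialkylborane-mediated reductive coupling of 1,3-enynes with aldehydes, which is known for high regioselectivity with this methyl-alkyne/alkene pattern. No ring is closed. The new C13 stereocentre has no dependable controlling element, because a β-silyloxy group induces only weakly in this manifold, and none is needed: both epimers converge on the ketone in step 21 and 13R is set by the reagent in step 22. The step needs regioselectivity (C12 rather than C11), secured by the conjugated C9=C10 olefin and the small methyl group, and chemoselectivity for the aldehyde over the δ-lactone, the β-substituted enoate and the trisubstituted polyene of 33, secured by the much faster oxidative cyclisation of an alkyne–aldehyde pair at room temperature.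

Step 21
Reactants: 34 coupling product (C13 epimers)
Product: 35 C13 ketone (13-oxo compound) of the 15,17-bis(triethylsilyl) ether 2-(trimethylsilyl)ethyl ester
Conditions: Dess–Martin periodinane, NaHCO3, CH2Cl2, 0 °C
Reagents that add atoms: none
Why: Dess–Martin oxidation should convert both C13 epimers into the single dienone under buffered non-acidic conditions.

Step 22
Reactants: 35 C13 ketone
Product: 36 (13R)-alcohol, the 15,17-bis(triethylsilyl) ether 2-(trimethylsilyl)ethyl ester of the target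
Conditions: (S)-2-methyl-CBS-oxazaborolidine (0.5 equiv), catecholborane, toluene, −78 °C
Reagents that add atoms: none
Why: In the Corey–Bakshi–Shibata reduction the (S)-oxazaborolidine binds the ketone with the α-methyldienyl group as the large substituent and should deliver hydride 1,2 to give the 13R allylic alcohol (13,15-syn).

Step 23
Reactants: 36 (13R)-alcohol
Product: 37 CNP0198746.1
Conditions: Bu4NF, AcOH (1:1), THF, 0 °C to rt
Reagents that add atoms: none
Why: Fluoride-mediated desilylation buffered with acetic acid should cleave both triethylsilyl ethers and the 2-(trimethylsilyl)ethyl ester (β-elimination with loss of ethylene) in one operation without harming the δ-lactone or the allylic alcohols.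

**Compound list**
1 | 4,4-diethoxybut-1-ene | C=CCC(OCC)OCC | starting material
2 | (E)-crotonaldehyde | C/C=C/C=O | starting material
3 | (2E)-5,5-diethoxypent-2-enal | CCOC(OCC)C/C=C/C=O | intermediate
4 | dimethyl malonate | COC(=O)CC(=O)OC | starting material
5 | dimethyl 2-[(3S)-1,1-diethoxy-5-oxopentan-3-yl]propanedioate | O=CC[C@@H](CC(OCC)OCC)C(C(=O)OC)C(=O)OC | intermediate
6 | dimethyl 2-[(3S,5R,6R)-1,1-diethoxy-5-hydroxy-6-methyloct-7-en-3-yl]propanedioate | C=C[C@@H](C)[C@H](O)C[C@@H](CC(OCC)OCC)C(C(=O)OC)C(=O)OC | intermediate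
7 | methyl (4S,6R)-6-[(2R)-but-3-en-2-yl]-4-(2,2-diethoxyethyl)-2-oxooxane-3-carboxylate (C3 epimers) | C=C[C@@H](C)[C@H]1C[C@@H](CC(OCC)OCC)C(C(=O)OC)C(=O)O1 | intermediate
8 | (4S,6R)-6-[(2R)-but-3-en-2-yl]-4-(2,2-diethoxyethyl)oxan-2-one | C=C[C@@H](C)[C@H]1C[C@@H](CC(OCC)OCC)CC(=O)O1 | intermediate
9 | (2S)-2-[(2R,4S)-4-(2,2-diethoxyethyl)-6-oxooxan-2-yl]propanal | O=C[C@@H](C)[C@H]1C[C@@H](CC(OCC)OCC)CC(=O)O1 | intermediate
10 | (4S,6R)-4-(2,2-diethoxyethyl)-6-[(2R,3E)-4-iodobut-3-en-2-yl]oxan-2-one | I/C=C/[C@@H](C)[C@H]1C[C@@H](CC(OCC)OCC)CC(=O)O1 | intermediate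
11 | propyne | CC#C | starting material
12 | (4S,6R)-4-(2,2-diethoxyethyl)-6-[(2R,3E)-hept-3-en-5-yn-2-yl]oxan-2-one | CC#C/C=C/[C@@H](C)[C@H]1C[C@@H](CC(OCC)OCC)CC(=O)O1 | intermediate
13 | 2-{(2R,4S)-2-[(2R,3E)-hept-3-en-5-yn-2-yl]-6-oxooxan-4-yl}acetaldehyde | CC#C/C=C/[C@@H](C)[C@H]1C[C@@H](CC=O)CC(=O)O1 | intermediate
14 | diethylphosphonoacetic acid | CCOP(=O)(OCC)CC(=O)O | starting material
15 | 2-(trimethylsilyl)ethanol | C[Si](C)(C)CCO | starting material
16 | 2-(trimethylsilyl)ethyl 2-(diethoxyphosphoryl)acetate | CCOP(=O)(OCC)CC(=O)OCC[Si](C)(C)C | intermediate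
17 | 2-(trimethylsilyl)ethyl (2E)-4-{(2R,4R)-2-[(2R,3E)-hept-3-en-5-yn-2-yl]-6-oxooxan-4-yl}but-2-enoate | CC#C/C=C/[C@@H](C)[C@H]1C[C@@H](C/C=C/C(=O)OCC[Si](C)(C)C)CC(=O)O1 | intermediate
18 | 2-methyl-1,3-oxazole-4-carbaldehyde | Cc1nc(C=O)co1 | starting material
19 | 2-(triphenylphosphoranylidene)propanal | CC(C=O)=P(c1ccccc1)(c1ccccc1)c1ccccc1 | starting material
20 | (2E)-2-methyl-3-(2-methyl-1,3-oxazol-4-yl)prop-2-enal | O=C/C(C)=C/c1coc(C)n1 | intermediate
21 | (triphenylphosphoranylidene)acetaldehyde | O=CC=P(c1ccccc1)(c1ccccc1)c1ccccc1 | starting material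
22 | (2E,4E)-4-methyl-5-(2-methyl-1,3-oxazol-4-yl)penta-2,4-dienal | O=C/C=C/C(C)=C/c1coc(C)n1 | intermediate
23 | (2E,4E,6E)-2,6-dimethyl-7-(2-methyl-1,3-oxazol-4-yl)hepta-2,4,6-trienal | O=C/C(C)=C/C=C/C(C)=C/c1coc(C)n1 | intermediate
24 | (4R)-4-benzyl-3-propanoyl-1,3-oxazolidin-2-one | CCC(=O)N1[C@H](Cc2ccccc2)COC1=O | starting material
25 | dibutylboron (Z)-enolate of 24 | C/C=C(\OB(CCCC)CCCC)N1[C@H](Cc2ccccc2)COC1=O | intermediate
26 | (4R)-4-benzyl-3-[(2R,3R,4E,6E,8E)-3-hydroxy-2,4,8-trimethyl-9-(2-methyl-1,3-oxazol-4-yl)nona-4,6,8-trienoyl]-1,3-oxazolidin-2-one | CC(/C=C/C=C(\C)[C@H](O)[C@@H](C)C(=O)N1[C@H](Cc2ccccc2)COC1=O)=C\c1coc(C)n1 | intermediate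
27 | (2R,3R,4E,6E,8E)-3-hydroxy-N-methoxy-N,2,4,8-tetramethyl-9-(2-methyl-1,3-oxazol-4-yl)nona-4,6,8-trienamide | CC(/C=C/C=C(\C)[C@H](O)[C@@H](C)C(=O)N(C)OC)=C\c1coc(C)n1 | intermediate
28 | methyl acetate | COC(C)=O | starting material
29 | lithium enolate of methyl acetate | [Li]OC(=C)OC | intermediate
30 | methyl (4R,5R,6E,8E,10E)-5-hydroxy-4,6,10-trimethyl-11-(2-methyl-1,3-oxazol-4-yl)-3-oxoundeca-6,8,10-trienoate | CC(/C=C/C=C(\C)[C@H](O)[C@@H](C)C(=O)CC(=O)OC)=C\c1coc(C)n1 | intermediate
31 | methyl (3S,4S,5R,6E,8E,10E)-3,5-dihydroxy-4,6,10-trimethyl-11-(2-methyl-1,3-oxazol-4-yl)undeca-6,8,10-trienoate | CC(/C=C/C=C(\C)[C@H](O)[C@@H](C)[C@@H](O)CC(=O)OC)=C\c1coc(C)n1 | intermediate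
32 | methyl (3S,4S,5R,6E,8E,10E)-4,6,10-trimethyl-11-(2-methyl-1,3-oxazol-4-yl)-3,5-bis(triethylsilyloxy)undeca-6,8,10-trienoate | CC(/C=C/C=C(\C)[C@H](O[Si](CC)(CC)CC)[C@@H](C)[C@@H](O[Si](CC)(CC)CC)CC(=O)OC)=C\c1coc(C)n1 | intermediate
33 | (3S,4S,5R,6E,8E,10E)-4,6,10-trimethyl-11-(2-methyl-1,3-oxazol-4-yl)-3,5-bis(triethylsilyloxy)undeca-6,8,10-trienal | CC(/C=C/C=C(\C)[C@H](O[Si](CC)(CC)CC)[C@@H](C)[C@@H](O[Si](CC)(CC)CC)CC=O)=C\c1coc(C)n1 | intermediate
34 | 15,17-bis(triethylsilyl) ether 2-(trimethylsilyl)ethyl ester of the target, mixture of C13 epimers | CC(/C=C/C=C(\C)[C@H](O[Si](CC)(CC)CC)[C@@H](C)[C@@H](O[Si](CC)(CC)CC)CC(O)/C(C)=C/C=C/[C@@H](C)[C@H]1C[C@@H](C/C=C/C(=O)OCC[Si](C)(C)C)CC(=O)O1)=C\c1coc(C)n1 | intermediate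
35 | 13-oxo compound (dienone) of the 15,17-bis(triethylsilyl) ether 2-(trimethylsilyl)ethyl ester | CC(/C=C/C=C(\C)[C@H](O[Si](CC)(CC)CC)[C@@H](C)[C@@H](O[Si](CC)(CC)CC)CC(=O)/C(C)=C/C=C/[C@@H](C)[C@H]1C[C@@H](C/C=C/C(=O)OCC[Si](C)(C)C)CC(=O)O1)=C\c1coc(C)n1 | intermediate
36 | (13R)-15,17-bis(triethylsilyl) ether 2-(trimethylsilyl)ethyl ester of the target | CC(/C=C/C=C(\C)[C@H](O[Si](CC)(CC)CC)[C@@H](C)[C@@H](O[Si](CC)(CC)CC)C[C@@H](O)/C(C)=C/C=C/[C@@H](C)[C@H]1C[C@@H](C/C=C/C(=O)OCC[Si](C)(C)C)CC(=O)O1)=C\c1coc(C)n1 | intermediate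
37 | CNP0198746.1, (2E)-4-{(2R,4R)-2-[(2R,3E,5E,7R,9S,10S,11R,12E,14E,16E)-7,9,11-trihydroxy-6,10,12,16-tetramethyl-17-(2-methyl-1,3-oxazol-4-yl)heptadeca-3,5,12,14,16-pentaen-2-yl]-6-oxooxan-4-yl}but-2-enoic acid | CC(/C=C/C=C(\C)[C@H](O)[C@@H](C)[C@@H](O)C[C@@H](O)/C(C)=C/C=C/[C@@H](C)[C@H]1C[C@@H](C/C=C/C(=O)O)CC(=O)O1)=C\c1coc(C)n1 | target

**Step count and risks**
Total step count: 23. Longest linear sequence: 13 steps (steps 1–8, 10, 20–23; the eastern branch, steps 11–19 and 20–23, is equally long).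

Steps most likely to fail:

Step 20. Nickel may be sequestered by the oxazole and polyene of 33, or reductive consumption of the enoate of 17 may compete with the alkyne–aldehyde coupling. The fallback makes the same bond by a Nozaki–Hiyama–Kishi reaction. Setting out from 17, hydrozirconation with Cp2Zr(H)Cl (THF, rt; syn addition with zirconium at the methyl-bearing alkyne carbon) and iodinolysis with I2 would give the dienyl iodide 2-(trimethylsilyl)ethyl (2E)-4-{(2R,4R)-2-[(2R,3E,5E)-6-iodohepta-3,5-dien-2-yl]-6-oxooxan-4-yl}but-2-enoate F1. F1 would be coupled with 33 using CrCl2, catalytic NiCl2 and a chiral oxazoline–sulfonamide ligand chosen for the 13R series. This comes back to the route at 36 and makes steps 21 and 22 unnecessary.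

Step 17. Ionisation of the acid-labile trienyl carbinol at C17 in acetic acid may compete with the reduction. The fallback is a neutral Evans–Tishchenko reduction: setting out from 30, SmI2 (cat.) and acetaldehyde in THF at −10 °C would give the 15,17-anti monoester methyl (3S,4S,5R,6E,8E,10E)-5-acetoxy-3-hydroxy-4,6,10-trimethyl-11-(2-methyl-1,3-oxazol-4-yl)undeca-6,8,10-trienoate F4. Methanolysis of the acetate (K2CO3, MeOH, 0 °C) would come back to the route at 31.

Step 12. Over-homologation may occur, because the product dienal can react again with the formylmethylene ylide. The fallback sets out from 20: Horner–Wadsworth–Emmons olefination with triethyl phosphonoacetate (NaH, THF) would give ethyl (2E,4E)-4-methyl-5-(2-methyl-1,3-oxazol-4-yl)penta-2,4-dienoate F2. Reduction with i-Bu2AlH (CH2Cl2, −78 °C) would give (2E,4E)-4-methyl-5-(2-methyl-1,3-oxazol-4-yl)penta-2,4-dien-1-ol F3, and MnO2 oxidation (CH2Cl2, rt) would come back to the route at 22.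

Further compounds
F1 | step 20 | 2-(trimethylsilyl)ethyl (2E)-4-{(2R,4R)-2-[(2R,3E,5E)-6-iodohepta-3,5-dien-2-yl]-6-oxooxan-4-yl}but-2-enoate | I/C(C)=C/C=C/[C@@H](C)[C@H]1C[C@@H](C/C=C/C(=O)OCC[Si](C)(C)C)CC(=O)O1
F2 | step 12 | ethyl (2E,4E)-4-methyl-5-(2-methyl-1,3-oxazol-4-yl)penta-2,4-dienoate | CCOC(=O)/C=C/C(C)=C/c1coc(C)n1
F3 | step 12 | (2E,4E)-4-methyl-5-(2-methyl-1,3-oxazol-4-yl)penta-2,4-dien-1-ol | OC/C=C/C(C)=C/c1coc(C)n1
F4 | step 17 | methyl (3S,4S,5R,6E,8E,10E)-5-acetoxy-3-hydroxy-4,6,10-trimethyl-11-(2-methyl-1,3-oxazol-4-yl)undeca-6,8,10-trienoate | CC(/C=C/C=C(\C)[C@H](OC(C)=O)[C@@H](C)[C@@H](O)CC(=O)OC)=C\c1coc(C)n1
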